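**Retrosynthetic overview**
- Target ⇒ imide N–C(O) disconnection: (R)-3-acetyl-5-isobutyltetramic acid (as its dianion) + (E)-dodec-2-enoyl chloride; the N-acylation is done last.
- (E)-Dodec-2-enoyl chloride ⇒ (E)-dodec-2-enoic acid ⇒ decanal + a stabilised C2 ylide (Wittig).
- 3-Acetyl group ⇒ O-acylation / O→C acyl shift on N-Boc-(R)-5-isobutyltetramic acid.
- N-Boc tetramic acid ⇒ key C3–C4 bond by intermolecular Claisen-type C-acylation of Meldrum's acid with N-Boc-D-leucine; then the only ring (the pyrrolidine-2,4-dione) is closed at N1–C2 by thermal acylketene lactamisation.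
- The single stereocentre (C5, R) comes from D-leucine and is carried through unchanged.

Assumption: tetramic acids are drawn in one tautomeric form (2,4-dione for 6, 4-hydroxy enol for the 3-acetyl compounds, as in the target SMILES); tautomers are not distinguished.

**Route**

Step 1
Reactants: 1 D-leucine
Product: 2 N-Boc-D-leucine, i.e. (2R)-2-[(tert-butoxycarbonyl)amino]-4-methylpentanoic acid
Conditions: Boc2O (1.1 equiv), Et3N (1.5 equiv), dioxane/H2O 1:1, 0 °C to rt, 16 h; 5% aq. KHSO4 to pH 3, EtOAc; dried by toluene azeotrope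
Reagents that add atoms: di-tert-butyl dicarbonate, CC(C)(C)OC(=O)OC(=O)OC(C)(C)C
Why: Carbamate formation (Boc protection) at the amine does not touch the stereocentre, and the urethane group suppresses oxazolone racemisation when the acid is activated later.

Step 2
Reactants: 2 N-Boc-D-leucine; 3 Meldrum's acid (2,2-dimethyl-1,3-dioxane-4,6-dione)
Product: 4 tert-butyl N-[(2R)-1-(2,2-dimethyl-4,6-dioxo-1,3-dioxan-5-ylidene)-1-hydroxy-4-methylpentan-2-yl]carbamate (acyl Meldrum's acid, enol form)
Conditions: N,N'-dicyclohexylcarbodiimide (DCC, 1.1 equiv), 4-(dimethylamino)pyridine (1.5 equiv), CH2Cl2, −5 to 0 °C, 16 h; filter, wash with 5% aq. KHSO4, concentrate below 30 °C, use crude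
Reagents that add atoms: none
Why: Intermolecular Claisen-type condensation in which the carbodiimide/acylpyridinium-activated acid C-acylates the Meldrum's acid enolate, forging the future C3–C4 bond; the urethane-protected α-centre keeps its (R) configuration.

Step 3
Reactants: 4 acyl Meldrum's acid
Product: 6 tert-butyl (2R)-2-(2-methylpropyl)-3,5-dioxopyrrolidine-1-carboxylate (N-Boc-(R)-5-isobutyltetramic acid), via acylketene 5 (not isolated)
Conditions: EtOAc, reflux, 45 min; cool, crystallise from EtOAc/hexane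
Reagents that add atoms: none
Why: Thermal fragmentation of the acyl Meldrum's acid (loss of acetone and CO2) gives an acylketene that is trapped by the carbamate N–H in a 5-exo lactamisation under neutral conditions, so C5 stays (R).

Step 4
Reactants: 6 N-Boc-(R)-5-isobutyltetramic acid
Product: 8 tert-butyl (2R)-4-acetyl-3-hydroxy-2-(2-methylpropyl)-5-oxo-2,5-dihydro-1H-pyrrole-1-carboxylate, via 4-O-acetyl enol ester 7 (not isolated)
Conditions: AcOH (1.1 equiv), DCC (1.2 equiv), 4-(dimethylamino)pyridine (1.5 equiv), CH2Cl2, 0 °C to rt, 16 h; filter, wash with 5% aq. KHSO4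
Reagents that add atoms: acetic acid, CC(=O)O
Why: Steglich O-acylation of the enol followed by 4-(dimethylamino)pyridine-mediated O→C 1,3-acyl shift (Yoshii protocol, a Fries-type rearrangement) gives the thermodynamically favoured chelated 3-acetyl tetramic acid without involving C5.

Step 5
Reactants: 8 N-Boc-3-acetyl tetramic acid
Product: 9 (5R)-3-acetyl-4-hydroxy-5-(2-methylpropyl)-1,5-dihydro-2H-pyrrol-2-one
Conditions: TFA/CH2Cl2 1:3, 0 °C to rt, 1.5 h; evaporate, toluene azeotrope
Reagents that add atoms: none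
Why: Acidolytic Boc cleavage (tert-butyl cation loss, then decarboxylation) leaves the acid-stable 3-acyltetramic acid and its C5 centre untouched.

Step 6
Reactants: 10 decanal; 11 ethyl (triphenylphosphoranylidene)acetate
Product: 12 ethyl (2E)-dodec-2-enoate
Conditions: CH2Cl2, rt, 16 h; hexane trituration to remove Ph3PO, flash chromatography
Reagents that add atoms: none
Why: Wittig olefination with a stabilised ylide gives the (E)-enoate with high selectivity (typically ≥95:5), and the minor Z isomer is removed by chromatography.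

Step 7
Reactants: 12 ethyl (2E)-dodec-2-enoate
Product: 13 (2E)-dodec-2-enoic acid
Conditions: LiOH·H2O (2 equiv), THF/H2O 3:1, rt, 12 h; then 1 M HCl to pH 2
Reagents that add atoms: lithium hydroxide, [Li+].[OH-]
Why: Saponification (acyl-oxygen ester hydrolysis) at room temperature does not disturb the conjugated (E)-alkene.

Step 8
Reactants: 13 (2E)-dodec-2-enoic acid
Product: 14 (2E)-dodec-2-enoyl chloride
Conditions: (COCl)2 (1.5 equiv), N,N-dimethylformamide (1 mol %), CH2Cl2, 0 °C to rt, 2 h; evaporate, use at once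
Reagents that add atoms: oxalyl chloride, O=C(Cl)C(=O)Cl
Why: N,N-Dimethylformamide-catalysed (Vilsmeier-type) acid chloride formation runs without base, so the alkene neither isomerises nor deconjugates.

Step 9
Reactants: 9 (5R)-3-acetyl-5-isobutyltetramic acid; 14 (2E)-dodec-2-enoyl chloride
Product: 16 reutericyclin C, via dilithium dianion 15 (not isolated)
Conditions: n-BuLi (2.05 equiv), THF, −78 °C, 30 min; then 14 (1.1 equiv), −78 to −20 °C, 2 h; 1 M HCl quench; reversed-phase chromatography (C18, MeCN/H2O, 0.1% HCO2H)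
Reagents that add atoms: none
Why: The first equivalent of base forms the unreactive delocalised tricarbonyl enolate and the second the far more nucleophilic lactam N-anion, which undergoes nucleophilic acyl substitution on the acid chloride (imide formation); low temperature and an acidic quench keep C5 (R).

**Compound list**

1 | D-leucine, (2R)-2-amino-4-methylpentanoic acid | CC(C)C[C@@H](N)C(=O)O | starting material
2 | N-Boc-D-leucine, (2R)-2-[(tert-butoxycarbonyl)amino]-4-methylpentanoic acid | CC(C)C[C@@H](NC(=O)OC(C)(C)C)C(=O)O | intermediate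
3 | Meldrum's acid, 2,2-dimethyl-1,3-dioxane-4,6-dione | CC1(C)OC(=O)CC(=O)O1 | starting material
4 | tert-butyl N-[(2R)-1-(2,2-dimethyl-4,6-dioxo-1,3-dioxan-5-ylidene)-1-hydroxy-4-methylpentan-2-yl]carbamate (acyl Meldrum's acid) | CC(C)C[C@@H](NC(=O)OC(C)(C)C)C(O)=C1C(=O)OC(C)(C)OC1=O | intermediate
5 | acylketene, tert-butyl N-[(4R)-6-methyl-1,3-dioxohept-1-en-4-yl]carbamate (transient, formed in the flask) | CC(C)C[C@@H](NC(=O)OC(C)(C)C)C(=O)C=C=O | intermediate
6 | tert-butyl (2R)-2-(2-methylpropyl)-3,5-dioxopyrrolidine-1-carboxylate (N-Boc-(R)-5-isobutyltetramic acid) | CC(C)C[C@@H]1C(=O)CC(=O)N1C(=O)OC(C)(C)C | intermediate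
7 | tert-butyl (2R)-3-(acetyloxy)-2-(2-methylpropyl)-5-oxo-2,5-dihydro-1H-pyrrole-1-carboxylate (4-O-acetyl enol ester, formed in the flask) | CC(C)C[C@@H]1C(OC(C)=O)=CC(=O)N1C(=O)OC(C)(C)C | intermediate
8 | tert-butyl (2R)-4-acetyl-3-hydroxy-2-(2-methylpropyl)-5-oxo-2,5-dihydro-1H-pyrrole-1-carboxylate | CC(C)C[C@@H]1C(O)=C(C(C)=O)C(=O)N1C(=O)OC(C)(C)C | intermediate
9 | (5R)-3-acetyl-4-hydroxy-5-(2-methylpropyl)-1,5-dihydro-2H-pyrrol-2-one | CC(C)C[C@@H]1C(O)=C(C(C)=O)C(=O)N1 | intermediate
10 | decanal | CCCCCCCCCC=O | starting material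
11 | ethyl (triphenylphosphoranylidene)acetate | CCOC(=O)C=P(c1ccccc1)(c1ccccc1)c1ccccc1 | starting material
12 | ethyl (2E)-dodec-2-enoate | CCCCCCCCC/C=C/C(=O)OCC | intermediate
13 | (2E)-dodec-2-enoic acid | CCCCCCCCC/C=C/C(=O)O | intermediate
14 | (2E)-dodec-2-enoyl chloride | CCCCCCCCC/C=C/C(=O)Cl | intermediate
15 | dilithium salt of 9 (enolate O and lactam N deprotonated, formed in the flask) | CC(C)C[C@@H]1C([O-])=C(C(C)=O)C(=O)[N-]1.[Li+].[Li+] | intermediate
16 | reutericyclin C, (5R)-3-acetyl-1-[(2E)-dodec-2-enoyl]-4-hydroxy-5-(2-methylpropyl)-1,5-dihydro-2H-pyrrol-2-one | CCCCCCCCC/C=C/C(=O)N1C(=O)C(C(C)=O)=C(O)[C@H]1CC(C)C | target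

**Step count and risks**

Total steps: 9. Longest linear sequence: 6 steps (1 → 2 → 4 → 6 → 8 → 9 → 16; steps 1, 2, 3, 4, 5 and 9). The side chain (steps 6–8) joins in step 9.

Three steps most likely to fail:

Step 9 (N-acylation of the dianion). Risks are competing O-acylation, poor solubility of the dilithium salt, and epimerisation at C5 of the imide product. The fallback installs the N-acyl group before the 3-acetyl group, on an O-protected tetramate whose lactam N–H is the only acidic site. It sets out from 6 and comes back to the route at 16. Mitsunobu O-alkylation of 6 (allyl alcohol, PPh3, DIAD, THF, 0 °C to rt) gives tert-butyl (2R)-3-(allyloxy)-2-isobutyl-5-oxo-2,5-dihydro-1H-pyrrole-1-carboxylate F1. TFA/CH2Cl2 removes the Boc group to give (5R)-4-(allyloxy)-5-isobutyl-1,5-dihydro-2H-pyrrol-2-one F2. Deprotonation with n-BuLi (1.05 equiv, THF, −78 °C) and addition of 14 gives (5R)-4-(allyloxy)-1-[(2E)-dodec-2-enoyl]-5-isobutyl-1,5-dihydro-2H-pyrrol-2-one F3. Pd(PPh3)4 (zerovalent palladium, 5 mol %) with dimedone in THF at rt transfers the allyl group to dimedone and releases (5R)-1-[(2E)-dodec-2-enoyl]-4-hydroxy-5-isobutyl-1,5-dihydro-2H-pyrrol-2-one F4. Acetic acid, DCC and 4-(dimethylamino)pyridine in CH2Cl2 (the conditions of step 4) then give 16.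

Step 4 (C3-acetylation by O-acylation and acyl shift). Risks are incomplete O→C migration, N-acylurea formation, and a product that is hard to chromatograph. The fallback is a Lewis-acid-mediated direct C-acylation of the unprotected tetramic acid. It sets out from 6 and comes back at 9. TFA/CH2Cl2 gives (5R)-5-isobutylpyrrolidine-2,4-dione F5, used at once. Acetyl chloride in BF3·OEt2 at 70 °C gives the difluoroboron chelate of (5R)-3-acetyl-5-isobutyltetramic acid F6. Heating F6 in methanol breaks the chelate and delivers 9.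

Step 2 (C-acylation of Meldrum's acid). Risks are incomplete acylation, N-acylurea formation, and slight racemisation with excess base; the enantiopurity of 6 should be checked by chiral HPLC. The fallback brings the acetyl group in before ring closure and closes the ring by an intramolecular Claisen (Lacey–Dieckmann) reaction. It sets out from 1 and comes back at 9. SOCl2 in MeOH (0 °C to reflux) gives methyl D-leucinate hydrochloride F7. 2,2,6-Trimethyl-4H-1,3-dioxin-4-one and Et3N in refluxing toluene (acetylketene transfer) give methyl N-(3-oxobutanoyl)-D-leucinate F8. Cyclisation with Bu4NF in THF at rt, chosen to avoid C5 epimerisation, followed by acidification gives 9.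

**Further compounds**

F1 | step 9 | tert-butyl (2R)-3-(allyloxy)-2-(2-methylpropyl)-5-oxo-2,5-dihydro-1H-pyrrole-1-carboxylate | CC(C)C[C@@H]1C(OCC=C)=CC(=O)N1C(=O)OC(C)(C)C
F2 | step 9 | (5R)-4-(allyloxy)-5-(2-methylpropyl)-1,5-dihydro-2H-pyrrol-2-one | CC(C)C[C@@H]1C(OCC=C)=CC(=O)N1
F3 | step 9 | (5R)-4-(allyloxy)-1-[(2E)-dodec-2-enoyl]-5-(2-methylpropyl)-1,5-dihydro-2H-pyrrol-2-one | CCCCCCCCC/C=C/C(=O)N1C(=O)C=C(OCC=C)[C@H]1CC(C)C
F4 | step 9 | (5R)-1-[(2E)-dodec-2-enoyl]-4-hydroxy-5-(2-methylpropyl)-1,5-dihydro-2H-pyrrol-2-one | CCCCCCCCC/C=C/C(=O)N1C(=O)C=C(O)[C@H]1CC(C)C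
F5 | step 4 | (5R)-5-(2-methylpropyl)pyrrolidine-2,4-dione | CC(C)C[C@@H]1C(=O)CC(=O)N1
F6 | step 4 | difluoroboron chelate of (5R)-3-acetyl-5-(2-methylpropyl)tetramic acid (boron bridging the C4–O and acetyl O) | CC(C)C[C@@H]1C2=C(C(=O)N1)C(C)=[O+][B-](F)(F)O2
F7 | step 2 | methyl D-leucinate hydrochloride | CC(C)C[C@@H](N)C(=O)OC.Cl
F8 | step 2 | methyl N-(3-oxobutanoyl)-D-leucinate | CC(C)C[C@@H](NC(=O)CC(C)=O)C(=O)OC
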